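The readings stem from a simulated flask from invented constants; scatter was added.

I decided to reckon the flask by the fraction of substrate left, not by the target made.

| flask | substrate | reagent | base | remark | time |
|---|---|---|---|---|---|
| green | 14 mM (fed, over 8.0 min) | 4 equiv | 0.30 equiv | run made earlier |  |
| ochre | 54 mM (fed, over 8.0 min) | 4 equiv | 0.30 equiv | run made earlier |  |
| red | 27 mM (fed, over 8.0 min) | 8 equiv | 0.30 equiv | run made earlier |  |
| flask | 27 mM (fed, over 8.0 min) | 4.00 equiv | 0.300 equiv |  | 30 min |

| run | time / min | target / % | substrate / % |
|---|---|---|---|
| green | 3.00 | 0 | 38 |
| green | 8.00 | 0 | 99 |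
| green | 15.0 | 6 | 93 |
| green | 25.0 | 8 | 89 |
| ochre | 6.00 | 2 | 69 |
| ochre | 12.0 | 10 | 82 |
| ochre | 20.0 | 21 | 63 |
| ochre | 25.0 | 55 | 22 |
| red | 3.00 | 4 | 38 |
| red | 8.00 | 3 | 91 |
| red | 15.0 | 15 | 76 |
| red | 25.0 | 46 | 44 |

(scatter of a reading: 2 percentage points)

- the numbers in the tables scatter with a standard deviation of 2 percentage points
- percentages count the whole charge, also what has not yet gone in

- amount of target in percent of the substrate charged, at 6.0 min, 15 min and 30 min

After its feed, the readings of the green run showed substrate falling at about 0.00626 /min, a pseudo-first-order rate read from the log of the fraction left. Red, with reagent at 216 mM, lost it at 0.0257 /min between 8.00 min and 15.0 min. That is a rate ratio of 4.11 for a reagent ratio of 3.86, so I scaled the rate with reagent and gave the flask 0.0121 /min.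

Ochre, with red's reagent concentration, left that line: once its substrate read under about 70.0 %, it fell at 0.210 /min between 20.0 min and 25.0 min, faster than red's slow rate. Green, still at 89 % at its last reading, stayed slow. That level is the charge less the base equivalents, the same in green, ochre and red, so I supposed the base holds back something made along with the target.

The ladder for the flask starts at the middle of the feed, 4.00 min. From there, the slow rate brings the substrate left down to that level at 33.5 min; this clock time, the fill time of the base, is the quantity I carried. The asked end, 30 min, comes earlier, so I kept the flask on the slow line. Its half-life on that line, 57.4 min, is longer still.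

On that line the flask keeps 73.0 % of its substrate at 30 min. The last green reading showed about 72.7 % of the lost substrate as target, a rough ratio given the scatter, so I expected target at 1.98 %, 9.05 % and 19.6 %.

The forecast gave 1.5 %, 8 % and 22 %, the last above mine, holding that “the percent conversion depends mainly on reagent concentration”.

The flask gave 1.81 %, 7.86 % and 16.2 %.

    substrate + target → side product (k = 0.0180 /M/s)
    substrate + reagent + by-product → target + 2 by-product (k = 2.00 /M²/s)
    substrate + reagent → target + by-product (k = 0.00130 /M/s)
    base + by-product ⇌ salt, settled at all times (K = 5800 /M)
    reagent → decomposition product (k = 1.60 × 10⁻⁶ /s)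

At 30.0 min the flask still held substrate at 72.8 %, with 32.3 % of its base left, so it stood short of the fill I had reckoned for 33.5 min. Its target stayed at 16.2 % through two things acting together, the base parking by-product as salt and the shortness of the run: without the parking the same run gives 84.2 %, and a run ten times as long gives 66.1 %. The red run, with a reckoned fill time of 18.8 min, had passed it by 25.0 min, when its target read 46 %.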